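**Plan**

- Retrosynthetic cuts: first the aryl–C(=O) bond of the central (S)-2-methylbutanoyl group; then the two outer aryl–C(=O) bonds, each traced back to a butanoate on the neighbouring oxygen and a bromine on the ring carbon; last the two CH2–central-ring bonds, with each outer-ring–CH2 bond traced back to a formyl group.
- Forward order: no ring is built. 2-Methylphloroglucinol is formylated (the future bridge carbon), O-methylated para to the formyl group, brominated at its last ring CH, capped as the bis(allyl ether) and reduced. Two such units are joined as benzylic cations to a bromine-blocked phloroglucinol tribenzyl ether, the allyl groups are removed and the four outer phenols are butanoylated. The twofold O-to-C acyl shift, central acylation and hydrogenolysis follow.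
- Enabling feature: in each outer ring the ketone carbon C1 lies between the C2–OH carbon and the C6–OMe carbon, and every other ring position is already occupied (bridge CH2, OH, CH3). A bromine on C1 and a butanoate on O2 therefore lead to the ketone by a 1,3 shift from O2 to C1.
- Stereochemistry: the single stereocentre is taken from commercial (S)-2-methylbutanoic acid and is introduced only after all strongly basic steps.

Key step: step 10

Remark: 1,3,5-tris(benzyloxy)benzene is taken as a purchasable starting material. The bromine placed on the central ring in step 6 is a placeholder that blocks the third central position during the coupling and leaves as the central C–H in step 10.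

**Route**

Step 1
Reactants: 1 2-methylphloroglucinol
Product: 3 2,4,6-trihydroxy-3-methylbenzaldehyde, via iminium chloride 2 (not isolated)
Conditions: POCl3 (1.1 equiv), DMF (1.2 equiv), EtOAc, 0 °C to rt; then H2O, 60 °C
Reagents that add atoms: N,N-dimethylformamide CN(C)C=O; water O
Why: Vilsmeier–Haack formylation should take one of the two equivalent free ring CH positions of the phloroglucinol nucleus, and one equivalent of reagent limits it to monoformylation.

Step 2
Reactants: 3 2,4,6-trihydroxy-3-methylbenzaldehyde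
Product: 4 2,6-dihydroxy-4-methoxy-3-methylbenzaldehyde
Conditions: Me2SO4 (1.0 equiv), K2CO3 (1.0 equiv), acetone, rt
Reagents that add atoms: dimethyl sulfate COS(=O)(=O)OC
Why: Williamson O-methylation with one equivalent of base should go to the 4-hydroxyl para to the formyl group, which is the most acidic and the only one not hydrogen-bonded to the carbonyl oxygen.

Step 3
Reactants: 4 2,6-dihydroxy-4-methoxy-3-methylbenzaldehyde
Product: 5 3-bromo-2,6-dihydroxy-4-methoxy-5-methylbenzaldehyde
Conditions: NBS (1.0 equiv), MeCN, 0 °C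
Reagents that add atoms: N-bromosuccinimide O=C1CCC(=O)N1Br
Why: Electrophilic aromatic bromination can only take the single remaining ring CH, which is activated by the flanking hydroxyl and methoxyl groups.

Step 4
Reactants: 5 3-bromo-2,6-dihydroxy-4-methoxy-5-methylbenzaldehyde
Product: 6 2,6-bis(allyloxy)-3-bromo-4-methoxy-5-methylbenzaldehyde
Conditions: allyl bromide (3 equiv), K2CO3 (3 equiv), DMF, 50 °C
Reagents that add atoms: allyl bromide C=CCBr
Why: Williamson etherification of both chelated phenols gives acid-stable, non-migrating ethers that block the quinone methide path in the next reduction and can later be removed beside benzyl ethers and aryl bromides.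

Step 5
Reactants: 6 2,6-bis(allyloxy)-3-bromo-4-methoxy-5-methylbenzaldehyde
Product: 7 [2,6-bis(allyloxy)-3-bromo-4-methoxy-5-methylphenyl]methanol
Conditions: NaBH4, THF/MeOH, 0 °C
Reagents that add atoms: none
Why: Borohydride reduction of the aldehyde should stop at the benzylic alcohol, because no free ortho-hydroxyl is left to open the quinone methide route to over-reduction.

Step 6
Reactants: 8 1,3,5-tris(benzyloxy)benzene
Product: 9 2-bromo-1,3,5-tris(benzyloxy)benzene
Conditions: NBS (1.0 equiv), CH2Cl2, −78 to 0 °C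
Reagents that add atoms: N-bromosuccinimide O=C1CCC(=O)N1Br
Why: Electrophilic aromatic bromination of the symmetric triether with one equivalent of reagent gives a single monobromide and leaves exactly two equivalent nucleophilic CH positions.

Step 7
Reactants: 7 [2,6-bis(allyloxy)-3-bromo-4-methoxy-5-methylphenyl]methanol (2.2 equiv); 9 2-bromo-1,3,5-tris(benzyloxy)benzene
Product: 10 1,3,5-tris(benzyloxy)-2-bromo-4,6-bis{[2,6-bis(allyloxy)-3-bromo-4-methoxy-5-methylphenyl]methyl}benzene
Conditions: BF3·OEt2 (0.3 equiv), 4 Å molecular sieves, CH2Cl2, −40 to 0 °C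
Reagents that add atoms: none
Why: In this Friedel–Crafts benzylation the Lewis acid ionises 7 to a benzylic cation stabilised by two ortho oxygens and one para oxygen, which should alkylate both free CH positions of 9, while the bromines rule out self-condensation of 7 and a third alkylation of the central ring.

Step 8
Reactants: 10 tribromo tetra-O-allyl trimer
Product: 11 2,2'-{[2,4,6-tris(benzyloxy)-5-bromo-1,3-phenylene]bis(methylene)}bis(4-bromo-5-methoxy-6-methylbenzene-1,3-diol)
Conditions: Pd(PPh3)4 (5 mol%), morpholine (10 equiv), THF, rt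
Reagents that add atoms: none
Why: In this Tsuji–Trost-type deallylation zerovalent palladium ionises each aryl allyl ether to a π-allyl complex of divalent palladium that morpholine intercepts, which should free the four outer phenols at room temperature without touching benzyl ethers or the hindered, electron-rich aryl bromides.

Step 9
Reactants: 11 tribromo tetraphenol; 12 butanoyl chloride (6 equiv)
Product: 13 1,3,5-tris(benzyloxy)-2-bromo-4,6-bis{[3-bromo-2,6-bis(butanoyloxy)-4-methoxy-5-methylphenyl]methyl}benzene
Conditions: 12 (6 equiv), pyridine, DMAP (cat.), CH2Cl2, 0 °C to rt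
Reagents that add atoms: butanoyl chloride CCCC(=O)Cl
Why: DMAP-catalysed O-acylation with an excess of the acid chloride should place one butanoyl group on each of the four outer phenols, so no selectivity between the two oxygens of an outer ring is needed, since only the ester next to bromine can migrate later.

Step 10
Reactants: 13 tribromo tetrabutanoate
Product: 16 1,3,5-tris(benzyloxy)-2,4-bis{[3-butanoyl-6-(butanoyloxy)-2-hydroxy-4-methoxy-5-methylphenyl]methyl}benzene, via trilithio tetraester 14 (not isolated), via trilithium bisphenoxide 15 (not isolated)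
Conditions: t-BuLi (6.2 equiv, added slowly), THF/Et2O/pentane (4:1:1), −100 °C; then AcOH, −100 °C to rt
Reagents that add atoms: none
Why: Lithium–bromine exchange with t-BuLi at −100 °C should outrun addition to the doubly ortho-substituted aryl esters and turn all three C–Br bonds into C–Li bonds. Each outer aryllithium then adds to the carbonyl of the butanoate on the adjacent oxygen through a strained four-membered alkoxide, which collapses to the aryl ketone and a lithium phenoxide, a 1,3 O-to-C acyl shift (anionic ortho-Fries rearrangement). The closest known reaction is the rearrangement of ortho-bromophenyl esters to ortho-hydroxyaryl ketones triggered by metal–halogen exchange; no ring is closed and no stereocentre is formed. The step needs chemoselectivity (exchange before ester attack or enolisation) and site selectivity, and the latter is built in: the lithiated carbon of an outer ring has the butanoyloxy carbon on one side and the methoxy carbon on the other, while the second butanoate of that ring sits para to it and cannot be reached. The central aryllithium, flanked by two benzyloxy groups and unable to reach any ester within the molecule, only waits for the acetic acid quench, which leaves the central C–H. No Lewis acid is present, so the diarylmethane links cannot migrate.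

Step 11
Reactants: 16 bis(hydroxyaryl ketone) dibutanoate
Product: 17 1,3,5-tris(benzyloxy)-2,4-bis[(3-butanoyl-2,6-dihydroxy-4-methoxy-5-methylphenyl)methyl]benzene
Conditions: K2CO3, MeOH/THF, rt
Reagents that add atoms: none
Why: Base-catalysed transesterification should remove the two remaining aryl butanoates before the base-sensitive stereocentre is present, and the bridges are safe because the central triether ring cannot depart as an anion.

Step 12
Reactants: 17 bis(dihydroxyaryl ketone)
Product: 18 1,3,5-tris(benzyloxy)-2,4-bis{[2,6-bis(benzyloxy)-3-butanoyl-4-methoxy-5-methylphenyl]methyl}benzene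
Conditions: BnBr (6 equiv), K2CO3, Bu4NI (cat.), DMF, 60 °C
Reagents that add atoms: benzyl bromide BrCc1ccccc1
Why: Williamson benzylation caps the four outer phenols, the two chelated ones included, so that the following acylation meets no free hydroxyl.

Step 13
Reactants: 18 hepta-O-benzyl bis(ketone); 19 (S)-2-methylbutanoic acid (3 equiv)
Product: 21 (2S)-1-(2,4,6-tris(benzyloxy)-3,5-bis{[2,6-bis(benzyloxy)-3-butanoyl-4-methoxy-5-methylphenyl]methyl}phenyl)-2-methylbutan-1-one, via mixed anhydride 20 (not isolated)
Conditions: 19 and (CF3CO)2O (3 equiv) premixed, CH2Cl2, 0 °C; then 18, 0 °C to rt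
Reagents that add atoms: none
Why: Friedel–Crafts acylation by the mixed trifluoroacetic anhydride should attack the only ring CH of the molecule, on the trialkoxy-activated central ring, and the stereocentre is carried over unchanged from 19 because no base is present that could form a ketene.

Step 14
Reactants: 21 hepta-O-benzyl agrimol B
Product: 22 agrimol B
Conditions: H2 (1 atm), Pd/C (10%), EtOAc/MeOH, rt
Reagents that add atoms: none
Why: Catalytic hydrogenolysis should cleave all seven benzyl ethers under neutral conditions that leave the aryl ketones, the methylene bridges and the alpha stereocentre untouched.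

**Compound list**

1 | 2-methylphloroglucinol (2-methylbenzene-1,3,5-triol) | Cc1c(O)cc(O)cc1O | starting material
2 | [(2,4,6-trihydroxy-3-methylphenyl)methylidene]dimethyliminium chloride | C[N+](C)=Cc1c(O)c(C)c(O)cc1O.[Cl-] | intermediate
3 | 2,4,6-trihydroxy-3-methylbenzaldehyde | O=Cc1c(O)c(C)c(O)cc1O | intermediate
4 | 2,6-dihydroxy-4-methoxy-3-methylbenzaldehyde | COc1cc(O)c(C=O)c(O)c1C | intermediate
5 | 3-bromo-2,6-dihydroxy-4-methoxy-5-methylbenzaldehyde | COc1c(Br)c(O)c(C=O)c(O)c1C | intermediate
6 | 2,6-bis(allyloxy)-3-bromo-4-methoxy-5-methylbenzaldehyde | COc1c(Br)c(OCC=C)c(C=O)c(OCC=C)c1C | intermediate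
7 | [2,6-bis(allyloxy)-3-bromo-4-methoxy-5-methylphenyl]methanol | COc1c(Br)c(OCC=C)c(CO)c(OCC=C)c1C | intermediate
8 | 1,3,5-tris(benzyloxy)benzene | c1ccc(COc2cc(OCc3ccccc3)cc(OCc3ccccc3)c2)cc1 | starting material
9 | 2-bromo-1,3,5-tris(benzyloxy)benzene | Brc1c(OCc2ccccc2)cc(OCc2ccccc2)cc1OCc1ccccc1 | intermediate
10 | 1,3,5-tris(benzyloxy)-2-bromo-4,6-bis{[2,6-bis(allyloxy)-3-bromo-4-methoxy-5-methylphenyl]methyl}benzene | COc1c(Br)c(OCC=C)c(Cc2c(OCc3ccccc3)c(Br)c(OCc3ccccc3)c(Cc3c(OCC=C)c(Br)c(OC)c(C)c3OCC=C)c2OCc2ccccc2)c(OCC=C)c1C | intermediate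
11 | 2,2'-{[2,4,6-tris(benzyloxy)-5-bromo-1,3-phenylene]bis(methylene)}bis(4-bromo-5-methoxy-6-methylbenzene-1,3-diol) | COc1c(Br)c(O)c(Cc2c(OCc3ccccc3)c(Br)c(OCc3ccccc3)c(Cc3c(O)c(Br)c(OC)c(C)c3O)c2OCc2ccccc2)c(O)c1C | intermediate
12 | butanoyl chloride | CCCC(=O)Cl | starting material
13 | 1,3,5-tris(benzyloxy)-2-bromo-4,6-bis{[3-bromo-2,6-bis(butanoyloxy)-4-methoxy-5-methylphenyl]methyl}benzene (precursor of the key step) | COc1c(Br)c(OC(=O)CCC)c(Cc2c(OCc3ccccc3)c(Br)c(OCc3ccccc3)c(Cc3c(OC(=O)CCC)c(Br)c(OC)c(C)c3OC(=O)CCC)c2OCc2ccccc2)c(OC(=O)CCC)c1C | intermediate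
14 | triply lithiated tetraester (each Br of 13 replaced by Li) | COc1c([Li])c(OC(=O)CCC)c(Cc2c(OCc3ccccc3)c([Li])c(OCc3ccccc3)c(Cc3c(OC(=O)CCC)c([Li])c(OC)c(C)c3OC(=O)CCC)c2OCc2ccccc2)c(OC(=O)CCC)c1C | intermediate
15 | dilithium bis(phenoxide) of 16 that still carries the central aryllithium | COc1c(C(=O)CCC)c(O[Li])c(Cc2c(OCc3ccccc3)c([Li])c(OCc3ccccc3)c(Cc3c(O[Li])c(C(=O)CCC)c(OC)c(C)c3OC(=O)CCC)c2OCc2ccccc2)c(OC(=O)CCC)c1C | intermediate
16 | 1,3,5-tris(benzyloxy)-2,4-bis{[3-butanoyl-6-(butanoyloxy)-2-hydroxy-4-methoxy-5-methylphenyl]methyl}benzene (product of the key step) | COc1c(C(=O)CCC)c(O)c(Cc2c(OCc3ccccc3)cc(OCc3ccccc3)c(Cc3c(O)c(C(=O)CCC)c(OC)c(C)c3OC(=O)CCC)c2OCc2ccccc2)c(OC(=O)CCC)c1C | intermediate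
17 | 1,3,5-tris(benzyloxy)-2,4-bis[(3-butanoyl-2,6-dihydroxy-4-methoxy-5-methylphenyl)methyl]benzene | COc1c(C(=O)CCC)c(O)c(Cc2c(OCc3ccccc3)cc(OCc3ccccc3)c(Cc3c(O)c(C(=O)CCC)c(OC)c(C)c3O)c2OCc2ccccc2)c(O)c1C | intermediate
18 | 1,3,5-tris(benzyloxy)-2,4-bis{[2,6-bis(benzyloxy)-3-butanoyl-4-methoxy-5-methylphenyl]methyl}benzene | COc1c(C(=O)CCC)c(OCc2ccccc2)c(Cc2c(OCc3ccccc3)cc(OCc3ccccc3)c(Cc3c(OCc4ccccc4)c(C(=O)CCC)c(OC)c(C)c3OCc3ccccc3)c2OCc2ccccc2)c(OCc2ccccc2)c1C | intermediate
19 | (S)-2-methylbutanoic acid | CC[C@H](C)C(=O)O | starting material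
20 | (S)-2-methylbutanoic trifluoroacetic anhydride | CC[C@H](C)C(=O)OC(=O)C(F)(F)F | intermediate
21 | (2S)-1-(2,4,6-tris(benzyloxy)-3,5-bis{[2,6-bis(benzyloxy)-3-butanoyl-4-methoxy-5-methylphenyl]methyl}phenyl)-2-methylbutan-1-one | COc1c(C(=O)CCC)c(OCc2ccccc2)c(Cc2c(OCc3ccccc3)c(C(=O)[C@@H](C)CC)c(OCc3ccccc3)c(Cc3c(OCc4ccccc4)c(C(=O)CCC)c(OC)c(C)c3OCc3ccccc3)c2OCc2ccccc2)c(OCc2ccccc2)c1C | intermediate
22 | agrimol B, (2S)-1-{3,5-bis[(3-butanoyl-2,6-dihydroxy-4-methoxy-5-methylphenyl)methyl]-2,4,6-trihydroxyphenyl}-2-methylbutan-1-one | CCCC(=O)c1c(O)c(Cc2c(O)c(Cc3c(O)c(C)c(OC)c(C(=O)CCC)c3O)c(O)c(C(=O)[C@@H](C)CC)c2O)c(O)c(C)c1OC | target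

**Count and risks**

Total step count: 14. Longest linear sequence: 13 steps (steps 1–5 and 7–14, from 2-methylphloroglucinol); step 6 is a one-step side branch.

Steps most likely to fail:

1. Step 10. The alkyllithium may add to or enolise the butanoates, above all the two that are not meant to migrate. An outer aryllithium may also be protonated before the acyl shift. Either event removes an acyl group or leaves a debrominated ester. The fallback takes the spectator esters out of the substrate and sets out from 11. The two bromine-flanked phenols, the more acidic ones, would be acylated selectively with two equivalents of 12 and NaHCO3 in a two-phase system, to give the bis(bromine-side butanoate) diphenol F1. The remaining methyl-flanked phenols would be benzylated under neutral Mitsunobu conditions (BnOH, PPh3, DIAD) to the dibutanoate dibenzyl ether F2. Exchange of F2 with t-BuLi as in step 10 should give the bis(hydroxyaryl ketone) F3, which carries benzyl ethers in place of the spectator esters. Benzylation of its two chelated phenols (BnBr, K2CO3, DMF) comes back to the route at 18.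

2. Step 13. Attack at the crowded central CH between two benzyloxy groups may be slow. Acid-induced loss of benzyl groups, ipso attack with cleavage of a methylene bridge, or partial racemisation through the acylium ion could then compete. The fallback acylates a free phloroglucinol ring instead and sets out from 17. Hydrogenolysis (H2, Pd/C) of the three central benzyl ethers should give the heptaphenol F4. In parallel, 19 would be converted with oxalyl chloride and catalytic DMF into (S)-2-methylbutanoyl chloride F5. Classical Friedel–Crafts acylation of F4 with F5 and AlCl3 in nitrobenzene/CH2Cl2 at the only ring CH comes back to the route at 22.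

3. Step 7. The second alkylation of the bromine-deactivated, crowded central ring may stall at the mono-adduct. The benzylic cation may also be diverted into dibenzyl ethers or into ipso attack at the brominated carbon. The fallback forms the same bonds from an aryllithium and an aldehyde and sets out from 9 and 6. A second bromination of 9 (NBS) should give 2,4-dibromo-1,3,5-tris(benzyloxy)benzene F6. Double lithium–bromine exchange (t-BuLi, THF, −78 °C) and addition of two equivalents of aldehyde 6 would give the bis(diarylmethanol) F7 as a mixture of diastereomers. Ionic hydrogenation (Et3SiH, CF3CO2H, CH2Cl2, 0 °C) removes both hydroxyl groups to give the tetra-O-allyl dibromide F8, which has a free central CH. Deallylation as in step 8 gives the dibromo tetraphenol F9, and butanoylation as in step 9 gives the dibromo tetrabutanoate F10. Treatment of F10 with four equivalents of t-BuLi under the conditions of step 10 comes back to the route at 16.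

Further compounds
F1 | step 10 | 1,3,5-tris(benzyloxy)-2-bromo-4,6-bis{[3-bromo-2-(butanoyloxy)-6-hydroxy-4-methoxy-5-methylphenyl]methyl}benzene | COc1c(Br)c(OC(=O)CCC)c(Cc2c(OCc3ccccc3)c(Br)c(OCc3ccccc3)c(Cc3c(OC(=O)CCC)c(Br)c(OC)c(C)c3O)c2OCc2ccccc2)c(O)c1C
F2 | step 10 | 1,3,5-tris(benzyloxy)-2-bromo-4,6-bis{[6-(benzyloxy)-3-bromo-2-(butanoyloxy)-4-methoxy-5-methylphenyl]methyl}benzene | COc1c(Br)c(OC(=O)CCC)c(Cc2c(OCc3ccccc3)c(Br)c(OCc3ccccc3)c(Cc3c(OC(=O)CCC)c(Br)c(OC)c(C)c3OCc3ccccc3)c2OCc2ccccc2)c(OCc2ccccc2)c1C
F3 | step 10 | 1,3,5-tris(benzyloxy)-2,4-bis{[6-(benzyloxy)-3-butanoyl-2-hydroxy-4-methoxy-5-methylphenyl]methyl}benzene | COc1c(C(=O)CCC)c(O)c(Cc2c(OCc3ccccc3)cc(OCc3ccccc3)c(Cc3c(O)c(C(=O)CCC)c(OC)c(C)c3OCc3ccccc3)c2OCc2ccccc2)c(OCc2ccccc2)c1C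
F4 | step 13 | 2,4-bis[(3-butanoyl-2,6-dihydroxy-4-methoxy-5-methylphenyl)methyl]benzene-1,3,5-triol | COc1c(C(=O)CCC)c(O)c(Cc2c(O)cc(O)c(Cc3c(O)c(C(=O)CCC)c(OC)c(C)c3O)c2O)c(O)c1C
F5 | step 13 | (S)-2-methylbutanoyl chloride | CC[C@H](C)C(=O)Cl
F6 | step 7 | 2,4-dibromo-1,3,5-tris(benzyloxy)benzene | Brc1c(OCc2ccccc2)cc(OCc2ccccc2)c(Br)c1OCc1ccccc1
F7 | step 7 | [2,4,6-tris(benzyloxy)-1,3-phenylene]bis{[2,6-bis(allyloxy)-3-bromo-4-methoxy-5-methylphenyl]methanol}, mixture of diastereomers | COc1c(Br)c(OCC=C)c(C(O)c2c(OCc3ccccc3)cc(OCc3ccccc3)c(C(O)c3c(OCC=C)c(Br)c(OC)c(C)c3OCC=C)c2OCc2ccccc2)c(OCC=C)c1C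
F8 | step 7 | 1,3,5-tris(benzyloxy)-2,4-bis{[2,6-bis(allyloxy)-3-bromo-4-methoxy-5-methylphenyl]methyl}benzene | COc1c(Br)c(OCC=C)c(Cc2c(OCc3ccccc3)cc(OCc3ccccc3)c(Cc3c(OCC=C)c(Br)c(OC)c(C)c3OCC=C)c2OCc2ccccc2)c(OCC=C)c1C
F9 | step 7 | 2,2'-{[2,4,6-tris(benzyloxy)-1,3-phenylene]bis(methylene)}bis(4-bromo-5-methoxy-6-methylbenzene-1,3-diol) | COc1c(Br)c(O)c(Cc2c(OCc3ccccc3)cc(OCc3ccccc3)c(Cc3c(O)c(Br)c(OC)c(C)c3O)c2OCc2ccccc2)c(O)c1C
F10 | step 7 | 1,3,5-tris(benzyloxy)-2,4-bis{[3-bromo-2,6-bis(butanoyloxy)-4-methoxy-5-methylphenyl]methyl}benzene | COc1c(Br)c(OC(=O)CCC)c(Cc2c(OCc3ccccc3)cc(OCc3ccccc3)c(Cc3c(OC(=O)CCC)c(Br)c(OC)c(C)c3OC(=O)CCC)c2OCc2ccccc2)c(OC(=O)CCC)c1C
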